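The synthesis rests on the C1–C6 bond (target numbering: ring A = C1–C6, C1 = CMe2, C2 = CHBr, C5 = CHMe, C6 = spiro), which closes ring A last. The key step reads the C2(Br)–C1(Me2)–C6 triad as a bromonium ion opened at its tertiary carbon, and C6/C9 of ring B as the γ- and carbonyl carbons of an enone. A configurationally defined bromonium ion, released by silver from a vic-dibromide, is captured by the γ-carbon of a 1-silyloxycyclohexa-1,3-diene: one operation closes ring A, joins both quaternary carbons, sets the spiro centre and unveils the ring-B enone that later relays C8–Br and C9–Cl. The precursor is an acyclic dibromoheptyl chain from (S)-citronellal on that diene.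

Key step: step 5

Remark: C-numbers in the Why lines are those of the target skeleton (C1 = CMe2, C2 = CHBr, C5 = CHMe, C6 = spiro, C7 = CH2 next to C8HBr, C9 = C(Me)Cl, C10 and C11 = CH2); the L-series Shi ketone and Ph3PBr2 are assumed to be purchasable; compounds 3–6 are mixtures at the one ring (or α-aldehyde) centre that step 4 erases.

Step 1
Reactants: 1 (S)-citronellal; 2 methyl vinyl ketone
Product: 4 4-[(2S)-6-methylhept-5-en-2-yl]cyclohex-2-en-1-one (both epimers at ring C4), via keto-aldehyde Michael adduct 3 (not isolated)
Conditions: Et2NSiMe3 (10 mol %), MeCN, reflux; then aq. KOH, nBu4NOH (cat.), THF–Et2O, reflux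
Reagents that add atoms: none
Why: Amine-catalysed (enamine) Michael addition of the aldehyde α-carbon to the enone followed by base-mediated intramolecular aldol condensation (Robinson-type annulation to a 4-substituted cyclohexenone) should leave the bought C5 stereocentre untouched, and the new ring centre does not matter because step 4 planarises it.

Step 2
Reactants: 4 4-[(2S)-6-methylhept-5-en-2-yl]cyclohex-2-en-1-one
Product: 5 4-{(2S)-4-[(2S)-3,3-dimethyloxiran-2-yl]butan-2-yl}cyclohex-2-en-1-one
Conditions: ent-Shi ketone (L-fructose-derived, 30 mol %), Oxone, K2CO3, nBu4NHSO4, MeCN–DMM/aq. borate–EDTA buffer (pH ca. 10.5), 0 °C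
Reagents that add atoms: Oxone (potassium peroxymonosulfate), OOS(=O)(=O)[O-].[K+]
Why: Shi asymmetric epoxidation (chiral dioxirane, spiro transition state) should take the electron-rich trisubstituted alkene in preference to the enone and set the (S)-oxirane carbon (the future C2) under catalyst control.

Step 3
Reactants: 5 4-{(2S)-4-[(2S)-3,3-dimethyloxiran-2-yl]butan-2-yl}cyclohex-2-en-1-one
Product: 6 4-[(2S,5R)-5,6-dibromo-6-methylheptan-2-yl]cyclohex-2-en-1-one
Conditions: Ph3PBr2 (1.2 equiv), MeCN, 0 → 23 °C
Reagents that add atoms: triphenylphosphine dibromide, BrP(Br)(c1ccccc1)(c1ccccc1)c1ccccc1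
Why: Deoxydibromination of an epoxide with a phosphine dihalide: bromide opens the P-activated oxirane at the tertiary carbon and the secondary C–O–PPh3+ is then replaced with inversion (directly or through the bridged bromonium ion), which should give the (5R)-bromide, the configuration of C2.

Step 4
Reactants: 6 4-[(2S,5R)-5,6-dibromo-6-methylheptan-2-yl]cyclohex-2-en-1-one
Product: 7 tert-butyl({4-[(2S,5R)-5,6-dibromo-6-methylheptan-2-yl]cyclohexa-1,3-dien-1-yl}oxy)dimethylsilane
Conditions: TBSOTf (1.3 equiv), Et3N (2.5 equiv), CH2Cl2, 0 → 23 °C (equilibrating); Et3N-buffered work-up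
Reagents that add atoms: tert-butyldimethylsilyl triflate, CC(C)(C)[Si](C)(C)OS(=O)(=O)C(F)(F)F
Why: Soft enolisation–silylation of an enone (silyl triflate/amine) under equilibrating conditions should favour loss of the γ-hydrogen to the fully conjugated 1-silyloxy-1,3-diene with two trisubstituted double bonds over the cross-conjugated α′-isomer, and it erases the ring stereocentre.

Step 5
Reactants: 7 tert-butyl({4-[(2S,5R)-5,6-dibromo-6-methylheptan-2-yl]cyclohexa-1,3-dien-1-yl}oxy)dimethylsilane
Product: 9 (6R,8R,11S)-8-bromo-7,7,11-trimethylspiro[5.5]undec-1-en-3-one, via bromiranium triflate 8 (not isolated)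
Conditions: AgOTf (1.2 equiv), 2,6-di-tert-butyl-4-methylpyridine (1.5 equiv), CH2Cl2 (high dilution), −78 → −30 °C, dark
Reagents that add atoms: none
Why: Silver abstracts the tertiary bromide with anchimeric assistance from the neighbouring C2–Br, so the bromonium ion forms with the C2 configuration intact; the γ-carbon (C6) of the silyl dienol ether opens it at the tertiary carbon C1 anti to bromine, and loss of the silyl group from the oxocarbenium ion leaves the C7=C8–C9=O enone. The closest known reaction types are the Lewis-acid or silver-promoted SN1 tert-alkylation of silyl enol ethers with tertiary halides in its vinylogous (γ-selective) Mukaiyama form, and bromonium-initiated cation–olefin cyclisation. Ring A closes through a six-membered chair, 6-endo with respect to the bromonium ion (Markovnikov opening at C1) and 6-exo-trig with respect to the C6=C7 bond of the diene. C2 and C5 are carried in, and the only new stereocentre, spiro C6, is set by that chair: anti-periplanar opening places C2–Br equatorial, which forces the C5 methyl axial, and this methyl should eclipse the C6=C7 π-bond (vinylic H) in preference to the C6–C11 σ-bond, so the flat vinyl arm becomes equatorial (cis to Br and Me) and the CH2 arm axial. The step needs γ- over α-attack (six- against eight-membered ring) and C–C bond formation faster than E1 proton loss; the tether length, the high nucleophilicity of the dienol ether, the absence of free Br+ or a second alkene (no bromonium scrambling), the hindered base and the low temperature secure this.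

Step 6
Reactants: 9 (6R,8R,11S)-8-bromo-7,7,11-trimethylspiro[5.5]undec-1-en-3-one
Product: 11 (2S,6S,8R,11S)-2,8-dibromo-7,7,11-trimethylspiro[5.5]undecan-3-one, via lithium enolate 10 (not isolated)
Conditions: L-Selectride (1.05 equiv), THF, −78 °C; NBS (1.1 equiv), −78 °C; then LiBr (cat.), THF, 23 °C
Reagents that add atoms: N-bromosuccinimide, O=C1CCC(=O)N1Br
Why: 1,4-Reduction of the β-unsubstituted enone gives the C8=C9 enolate regiospecifically and NBS brominates it at C8; bromide-catalysed SN2 epimerisation of the α-bromo ketone should then settle on the equatorial bromide cis to C1, because ring B keeps the smaller C5 arm of the spiro centre axial and an axial C8–Br would be syn-axial to it (thermodynamic control).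

Step 7
Reactants: 11 (2S,6S,8R,11S)-2,8-dibromo-7,7,11-trimethylspiro[5.5]undecan-3-one
Product: 12 (2S,3S,6S,8R,11S)-2,8-dibromo-3,7,7,11-tetramethylspiro[5.5]undecan-3-ol
Conditions: AlMe3 (3 equiv), toluene, −78 → −20 °C
Reagents that add atoms: trimethylaluminium, C[Al](C)C
Why: 1,2-Addition of excess trimethylaluminium in a hydrocarbon solvent (2:1 Al:ketone transition state, the O-bound aluminium avoiding the equatorial C8–Br) should transfer methyl axially and give the equatorial carbinol, with OH trans to bromine and the C9 methyl axial as in the target.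

Step 8
Reactants: 12 (2S,3S,6S,8R,11S)-2,8-dibromo-3,7,7,11-tetramethylspiro[5.5]undecan-3-ol
Product: 13 (2R,5S,6S,8S,9S)-2,8-dibromo-9-chloro-1,1,5,9-tetramethylspiro[5.5]undecane (target)
Conditions: SOCl2 (1.5 equiv), CH2Cl2, −30 → 0 °C (no base)
Reagents that add atoms: thionyl chloride, O=S(Cl)Cl
Why: Deoxychlorination of the tertiary alcohol through its chlorosulfite with retention: ionisation is followed by front-side ion-pair return (SNi) or by bridging of the vicinal bromine (neighbouring-group participation, double inversion) with chloride opening the bromonium ion at the tertiary C9 anti to Br, and both paths should give the trans Br/Cl pair.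

Compound list
1 | (S)-citronellal, (3S)-3,7-dimethyloct-6-enal | C[C@H](CC=O)CCC=C(C)C | starting material
2 | methyl vinyl ketone (but-3-en-2-one) | CC(=O)C=C | starting material
3 | (3S)-3,7-dimethyl-2-(3-oxobutyl)oct-6-enal (C2 epimers) | C[C@H](C(C=O)CCC(C)=O)CCC=C(C)C | intermediate (not isolated)
4 | 4-[(2S)-6-methylhept-5-en-2-yl]cyclohex-2-en-1-one (ring C4 epimers) | C[C@H](C1C=CC(=O)CC1)CCC=C(C)C | intermediate
5 | 4-{(2S)-4-[(2S)-3,3-dimethyloxiran-2-yl]butan-2-yl}cyclohex-2-en-1-one (ring C4 epimers) | C[C@H](C1C=CC(=O)CC1)CC[C@@H]2OC2(C)C | intermediate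
6 | 4-[(2S,5R)-5,6-dibromo-6-methylheptan-2-yl]cyclohex-2-en-1-one (ring C4 epimers) | C[C@H](C1C=CC(=O)CC1)CC[C@@H](Br)C(C)(C)Br | intermediate
7 | tert-butyl({4-[(2S,5R)-5,6-dibromo-6-methylheptan-2-yl]cyclohexa-1,3-dien-1-yl}oxy)dimethylsilane | C[C@H](C1=CC=C(O[Si](C)(C)C(C)(C)C)CC1)CC[C@@H](Br)C(C)(C)Br | intermediate
8 | (3R)-3-{(3S)-3-[4-(tert-butyldimethylsilyloxy)cyclohexa-1,3-dien-1-yl]butyl}-2,2-dimethylbromiran-1-ium triflate | C[C@H](C1=CC=C(O[Si](C)(C)C(C)(C)C)CC1)CC[C@H]2[Br+]C2(C)C.[O-]S(=O)(=O)C(F)(F)F | intermediate (not isolated)
9 | (6R,8R,11S)-8-bromo-7,7,11-trimethylspiro[5.5]undec-1-en-3-one | C[C@H]1CC[C@@H](Br)C(C)(C)[C@]12CCC(=O)C=C2 | intermediate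
10 | lithium (8R,11S)-8-bromo-7,7,11-trimethylspiro[5.5]undec-2-en-3-olate (spiro centre as in 11) | C[C@H]1CC[C@@H](Br)C(C)(C)[C@]12CCC([O-])=CC2.[Li+] | intermediate (not isolated)
11 | (2S,6S,8R,11S)-2,8-dibromo-7,7,11-trimethylspiro[5.5]undecan-3-one | C[C@H]1CC[C@@H](Br)C(C)(C)[C@]12CCC(=O)[C@@H](Br)C2 | intermediate
12 | (2S,3S,6S,8R,11S)-2,8-dibromo-3,7,7,11-tetramethylspiro[5.5]undecan-3-ol | C[C@H]1CC[C@@H](Br)C(C)(C)[C@]12CC[C@](C)(O)[C@@H](Br)C2 | intermediate
13 | (2R,5S,6S,8S,9S)-2,8-dibromo-9-chloro-1,1,5,9-tetramethylspiro[5.5]undecane | C[C@H]1CC[C@@H](Br)C(C)(C)[C@]12CC[C@](C)(Cl)[C@@H](Br)C2 | target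

Total step count: 8. Longest linear sequence: 8 steps (from 1).

Steps most likely to fail

1. Step 5 (key step). The two ring-B arms (vinyl C7 and CH2 C11) may be poorly differentiated in the closing chair, which must also carry the C5 methyl axial, so the spiro centre could form with low or inverted selectivity. The fallback sets out from 7 and comes back at 11; it no longer depends on that selectivity, because the saturated ring B has two constitutionally identical arms and only the position of C8–Br tells them apart. The same silver-mediated closure is run and the C6-epimeric enone (6S,8R,11S)-8-bromo-7,7,11-trimethylspiro[5.5]undec-1-en-3-one F1 (C10=C11 unsaturated, ring A unchanged) is taken on. Kinetic deprotonation at its only α′-CH2 (C8) with LDA in THF at −78 °C and bromination with NBS, followed by the LiBr equilibration of step 6, should give the α′-bromo enone 4,8-dibromo-7,7,11-trimethylspiro[5.5]undec-1-en-3-one F2. L-Selectride at −78 °C with an acetic acid quench then saturates C10=C11 and delivers 11. Enone 9 is brominated through its 1,4-reduction enolate and F1 through its cross-conjugated enolate, so both outcomes of the ring closure converge.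

2. Step 4. Kinetic removal of an α′-proton from the O-silylated enone may give the cross-conjugated 2-silyloxy-1,3-diene, which cannot close a six-membered ring, and the amine base may cause E2 loss of HBr from the tertiary bromide. The fallback sets out from 6 and comes back at 9; it replaces base-mediated silylation by acid-catalysed, thermodynamically controlled enol etherification, the classical route from conjugated enones to linear alkoxydienes. Treatment of 6 with HC(OMe)3 and catalytic TsOH in dioxane at 23 °C should give 1-methoxy-4-[(2S,5R)-5,6-dibromo-6-methylheptan-2-yl]cyclohexa-1,3-diene F3. Under the silver conditions of step 5 this closes to the O-methyl oxocarbenium triflate F4, which aqueous work-up hydrolyses to 9.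

3. Step 8. The tertiary chlorosulfite may ionise to an unbridged cation that loses a proton (E1), that is captured on the axial face to give the C9-epimeric chloride, or whose bromonium form is opened at C8 with a 1,2-shift of bromine. The fallback sets out from 9 and comes back at 13; it installs both halogens by anti addition to an alkene instead of substitution at C9. Conjugate reduction of 9 with L-Selectride and trapping with Comins' reagent gives the enol triflate (8R,11S)-8-bromo-7,7,11-trimethylspiro[5.5]undec-2-en-3-yl triflate F5. Iron-catalysed coupling with MeMgBr (Fe(acac)3, THF–NMP, −20 °C) gives the trisubstituted alkene 8-bromo-3,7,7,11-tetramethylspiro[5.5]undec-2-ene F6. Tetrabutylammonium dichlorobromate in CH2Cl2 at −78 °C should then add bromine to C8 and chloride to the tertiary C9 in anti fashion to reach 13; the trans relationship is guaranteed by the mechanism, while the facial choice rests on the substrate.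

Further compounds
F1 | step 5 | (6S,8R,11S)-8-bromo-7,7,11-trimethylspiro[5.5]undec-1-en-3-one | C[C@H]1CC[C@@H](Br)C(C)(C)[C@]12C=CC(=O)CC2
F2 | step 5 | 4,8-dibromo-7,7,11-trimethylspiro[5.5]undec-1-en-3-one (C4–Br equatorial, ring A and spiro centre as in F1) | C[C@H]1CC[C@@H](Br)C(C)(C)[C@]12C=CC(=O)[C@@H](Br)C2
F3 | step 4 | 1-methoxy-4-[(2S,5R)-5,6-dibromo-6-methylheptan-2-yl]cyclohexa-1,3-diene | C[C@H](C1=CC=C(OC)CC1)CC[C@@H](Br)C(C)(C)Br
F4 | step 4 | O-methyl oxocarbenium triflate of 9 | C[C@H]1CC[C@@H](Br)C(C)(C)[C@]12CCC(=[O+]C)C=C2.[O-]S(=O)(=O)C(F)(F)F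
F5 | step 8 | (8R,11S)-8-bromo-7,7,11-trimethylspiro[5.5]undec-2-en-3-yl trifluoromethanesulfonate (spiro centre as in 11) | C[C@H]1CC[C@@H](Br)C(C)(C)[C@]12CCC(OS(=O)(=O)C(F)(F)F)=CC2
F6 | step 8 | 8-bromo-3,7,7,11-tetramethylspiro[5.5]undec-2-ene (ring A and spiro centre as in 11) | C[C@H]1CC[C@@H](Br)C(C)(C)[C@]12CCC(C)=CC2
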